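(The earlier runs and the new flask were generated by integration with made-up constants; the scatter is artificial.)

The constants of the four steps are unknown, but the round can be read from its rate: starting material turns fresh carrier into spent carrier, salt in the second phase turns spent carrier back, and capture agent removes spent carrier as trapped intermediate.

| setting | summer | spring | gamma | alpha |
|---|---|---|---|---|
| starting material | 0.050 M | 0.10 M | 0.050 M | 0.050 M |
| salt in the second phase | 0.075 M | 0.075 M | 0.0750 M | 0.0750 M |
| capture agent | 1.7 mM | 2.5 mM | 2.50 mM | 2.50 mM |
| spent carrier | 5 mM | 5 mM | 12 mM | 5.0 mM |
| remark | run made earlier | run made earlier |  |  |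
| time |  |  | 10 min | 10 min |
| volume of the second phase over the first |  |  | 1.0 | 1.0 |

- summer (time / min: target / %, starting material / %, isomer of the product / %): 0.250: 0.1, 99.6, 0.5; 0.667: 1.8, 98.1, 0; 1.33: 7.4, 92.4, 0.2; 2.00: 11.0, 89.5, 0; 2.50: 12.8, 86.1, 1.5; 4.00: 20.1, 78.3, 0.9
- spring (time / min: target / %, starting material / %, isomer of the product / %): 0.667: 1.8, 98.1, 0.2; 1.33: 4.7, 95.4, 1.7; 2.00: 7.8, 93.0, 0.3; 2.50: 8.7, 91.2, 0.1; 3.00: 10.4, 88.7, 0.2; 4.00: 12.6, 85.5, 2.1

(each reading ± 0.5 percentage points)

* which of these there is most of at the end, counted by the starting material in it, gamma (isomer of the product / starting material / target)
* which of these there is most of at the end, counted by the starting material in it, alpha (isomer of the product / starting material / target)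
* how much there is at the end of the one of these that leads, in percent of the starting material charged: gamma
* how much there is at the end of the one of these that leads, in percent of the starting material charged: alpha

- in the second phase: salt in the second phase, spent salt in the second phase; everything else is in the first
- charges count per volume of the first phase; a concentration in a rate is the amount of a species over the volume of its own phase; every rate counts per litre of the first phase
- reactions considered so far: target + fresh carrier <-> isomer of the product + fresh carrier; starting material + fresh carrier -> target + spent carrier; spent carrier + salt in the second phase <-> fresh carrier + spent salt in the second phase; spent carrier + capture agent -> trapped intermediate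
- the earlier runs hold the two phases in the same ratio of volumes as the flask asked about

The summer run keeps 78.3% of its starting material at 4.00 min, and this gives the turnover frequency, the starting material consumed per minute per unit of working carrier, 0.542 min⁻¹ if capture takes no carrier. If capture instantly takes its equal in carrier, the same reading gives 0.822 min⁻¹ on the smaller working amount. Carried to alpha as straight lines, the first extreme leaves 45.8% starting material and the second 58.9%. The carrier lost lies between nothing and the capture agent charged, so my reckoning takes the middle, 52.3%, with starting material leading alpha. For gamma both lines overrun the charge, the first reaching 65.1 mM against 50 mM, so they bend and give no figure, and my reckoning names target as the leader in gamma without a number.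

The forecast names target at 46% for gamma and starting material at 67% for alpha, above my range, holding that “the capture agent quickly removes an equal amount of carrier”.

Gamma ends with target leading at 49.3%, and alpha with starting material leading at 56.2%.

    target + fresh carrier ⇌ isomer of the product + fresh carrier, rate k1*[target]*[fresh carrier] forward; the back reaction follows from the equilibrium constant (K = 3.10, k = 21.0 M⁻¹ min⁻¹)
    starting material + fresh carrier → target + spent carrier (k = 37.0 M⁻¹ min⁻¹)
    spent carrier + salt in the second phase ⇌ fresh carrier + spent salt in the second phase (K = 0.750, k = 16.0 M⁻¹ min⁻¹)
    spent carrier + capture agent → trapped intermediate (k = 21.0 M⁻¹ min⁻¹)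

Alpha has consumed 21.9 mM, or 0.438 min⁻¹ per unit of charged carrier over its 10 min, below the 0.542 min⁻¹ read from the summer run. The gap in target between gamma and alpha, 49.3% against 37.0%, comes from their difference in spent carrier. A neighbour of alpha charged with 0.12 M starting material consumes 0.587 min⁻¹ per unit of charged carrier, above 0.542 min⁻¹, and keeps 76% of its starting material.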